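The cyclohexene ring (C1 = CH bearing the side chain, C2 = CH2, C3 = vinylic CH, C4 = vinylic C bearing CH2O, C5 = CHOH, C6 = CH2) is read as a reduced, α-hydroxymethylated cyclohex-2-enone. C4–C5–C6 then come from tert-butyl acetoacetate, an acetone 1,3-dianion equivalent, and C1–C2–C3 from a silyl-capped enynal. One amine-catalysed Michael/aldol-condensation/decarboxylation operation joins C6 to C1 and C4 to C3, sets the C1 stereocentre under catalyst control and erases the activating ester. The alkyne is later turned into the branched skipped diene by ruthenium-catalysed alkene–alkyne coupling, and the C5 carbinol is relayed from C1 by Luche reduction.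

Key step: step 2

Remark: (S)-2-methylglycidol, 3-(trimethylsilyl)prop-2-ynal, the formyl ylide and the (R)-diarylprolinol silyl ether are assumed to be commercially available.

**Step 1**
Reactants: 1 3-(trimethylsilyl)prop-2-ynal; 2 (triphenylphosphoranylidene)acetaldehyde
Product: 3 (E)-5-(trimethylsilyl)pent-2-en-4-ynal
Conditions: CH2Cl2, 0 °C to rt
Reagents that add atoms: (triphenylphosphoranylidene)acetaldehyde 2, O=CC=P(c1ccccc1)(c1ccccc1)c1ccccc1
Why: Wittig olefination with a formyl-stabilised ylide, which reacts with the more electrophilic ynal rather than with the product enal and should give the (E)-alkene.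

**Step 2**
Reactants: 3 (E)-5-(trimethylsilyl)pent-2-en-4-ynal; 4 tert-butyl 3-oxobutanoate
Product: 7 (5S)-5-[(trimethylsilyl)ethynyl]cyclohex-2-en-1-one, via Michael adduct 5 (not isolated), via cyclised keto ester 6 (not isolated)
Conditions: (R)-2-{bis[3,5-bis(trifluoromethyl)phenyl](trimethylsilyloxy)methyl}pyrrolidine (10 mol %), toluene, rt; then TsOH·H2O (20 mol %), toluene, 80 °C
Reagents that add atoms: tert-butyl 3-oxobutanoate 4, CC(=O)CC(=O)OC(C)(C)C
Why: The amine turns enal 3 into an (E)-s-trans iminium ion, the α-carbon of 4 adds to its β-carbon (C6–C1 bond) on the face opposite the bulky C(Ar)2OSiMe3 group, and hydrolysis releases adduct 5. Acid then enolises the methyl ketone toward CH3, this enol attacks the aldehyde and water is lost (C4=C3 bond, giving 6), and the tert-butyl ester is cleaved with loss of 2-methylpropene and CO2. The closest known reaction type is the diarylprolinol silyl ether catalysed Michael addition of β-keto esters to enals followed by acid-mediated aldol condensation and decarboxylation to 5-substituted cyclohex-2-enones, a formal [3+3] annulation. The ring closes in a 6-(enolendo)-exo-trig aldol mode. The one new stereocentre (ring C1) is set by the catalyst, whose (R) enantiomer should give the (S) centre by attack anti to its shielding group. The step needs 1,4- over 1,2- and 1,6-addition, secured by iminium activation and by the silyl cap on the alkyne terminus, and closure only through the methyl-side enol, secured because the other α-carbon could only close a four-membered ring.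

**Step 3**
Reactants: 7 (5S)-5-[(trimethylsilyl)ethynyl]cyclohex-2-en-1-one
Product: 8 (5S)-5-ethynylcyclohex-2-en-1-one
Conditions: Bu4NF, AcOH, THF, 0 °C
Reagents that add atoms: none
Why: Fluoride-induced protodesilylation of the C(sp)–Si bond, with AcOH keeping the medium non-basic so that the enone and the C5 stereocentre should remain untouched.

**Step 4**
Reactants: 9 (S)-2-methylglycidol; 10 vinylmagnesium bromide
Product: 11 (R)-2-methylpent-4-ene-1,2-diol
Conditions: CuI (10 mol %), THF, −30 °C to 0 °C; aq. NH4Cl
Reagents that add atoms: vinylmagnesium bromide 10, C=C[Mg]Br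
Why: Copper-catalysed Grignard opening of the epoxide at its unsubstituted CH2 (SN2), which leaves the quaternary carbinol carbon untouched, so its configuration is retained and only the descriptor changes through the priority rules.

**Step 5**
Reactants: 8 (5S)-5-ethynylcyclohex-2-en-1-one; 11 (R)-2-methylpent-4-ene-1,2-diol
Product: 12 (5S)-5-[(4E,6R)-6,7-dihydroxy-6-methylhepta-1,4-dien-2-yl]cyclohex-2-en-1-one
Conditions: [CpRu(MeCN)3]PF6 (10 mol %), acetone, rt
Reagents that add atoms: none
Why: Ruthenium-catalysed alkene–alkyne coupling of the Alder-ene type, in which a ruthenacyclopentene joins the internal alkyne carbon to the terminal alkene carbon and β-hydride elimination from the allylic CH2 followed by reductive elimination should give the 1,1-disubstituted alkene and the new (E)-alkene, the branched regiochemistry being favoured by the branched propargylic carbon, with no stereocentre touched.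

**Step 6**
Reactants: 12 (5S)-5-[(4E,6R)-6,7-dihydroxy-6-methylhepta-1,4-dien-2-yl]cyclohex-2-en-1-one; 13 formaldehyde
Product: 14 (5S)-5-[(4E,6R)-6,7-dihydroxy-6-methylhepta-1,4-dien-2-yl]-2-(hydroxymethyl)cyclohex-2-en-1-one
Conditions: 37% aq. HCHO, 4-(dimethylamino)pyridine (20 mol %), THF/H2O, rt
Reagents that add atoms: formaldehyde 13, C=O
Why: Morita–Baylis–Hillman hydroxymethylation, in which the pyridine adds to the enone β-carbon, the enolate adds to formaldehyde and the catalyst is eliminated, placing CH2OH on the enone α-carbon (ring C4) without touching the skipped diene or the diol.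

**Step 7**
Reactants: 14 (5S)-5-[(4E,6R)-6,7-dihydroxy-6-methylhepta-1,4-dien-2-yl]-2-(hydroxymethyl)cyclohex-2-en-1-one; 15 2-methylpropanoyl chloride
Product: 16 (2R,3E)-2-hydroxy-2-methyl-6-[(1S)-4-{[(2-methylpropanoyl)oxy]methyl}-5-oxocyclohex-3-en-1-yl]hepta-3,6-dien-1-yl 2-methylpropanoate
Conditions: 2-methylpropanoyl chloride (2.2 equiv), pyridine, CH2Cl2, −20 °C to 0 °C
Reagents that add atoms: 2-methylpropanoyl chloride 15, CC(C)C(Cl)=O
Why: Acylation of the two primary alcohols by the acid chloride, the tertiary allylic alcohol being too hindered to react at low temperature without a nucleophilic catalyst.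

**Step 8**
Reactants: 16 (2R,3E)-2-hydroxy-2-methyl-6-[(1S)-4-{[(2-methylpropanoyl)oxy]methyl}-5-oxocyclohex-3-en-1-yl]hepta-3,6-dien-1-yl 2-methylpropanoate
Product: 17 (2R,3E)-2-hydroxy-6-[(1S,5S)-5-hydroxy-4-{[(2-methylpropanoyl)oxy]methyl}cyclohex-3-en-1-yl]-2-methylhepta-3,6-dien-1-yl 2-methylpropanoate
Conditions: NaBH4, CeCl3·7H2O, MeOH, −78 °C
Reagents that add atoms: none
Why: Luche 1,2-reduction, in which hydride adds axially to the half-chair enone carrying the side chain pseudo-equatorially and should give the pseudo-equatorial (S) alcohol cis to the C1 substituent, as in the reduction of carvone to cis-carveol, while both esters survive.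

**Compound list**
1 | 3-(trimethylsilyl)prop-2-ynal | C[Si](C)(C)C#CC=O | starting material
2 | (triphenylphosphoranylidene)acetaldehyde | O=CC=P(c1ccccc1)(c1ccccc1)c1ccccc1 | starting material
3 | (E)-5-(trimethylsilyl)pent-2-en-4-ynal | C[Si](C)(C)C#C/C=C/C=O | intermediate
4 | tert-butyl 3-oxobutanoate | CC(=O)CC(=O)OC(C)(C)C | starting material
5 | tert-butyl (3S)-2-acetyl-5-oxo-3-[(trimethylsilyl)ethynyl]pentanoate (C2 epimers) | C[Si](C)(C)C#C[C@H](C(C(C)=O)C(=O)OC(C)(C)C)CC=O | intermediate
6 | tert-butyl (1R,6S)-2-oxo-6-[(trimethylsilyl)ethynyl]cyclohex-3-ene-1-carboxylate (trans shown, C1 labile) | C[Si](C)(C)C#C[C@H]1CC=CC(=O)[C@@H]1C(=O)OC(C)(C)C | intermediate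
7 | (5S)-5-[(trimethylsilyl)ethynyl]cyclohex-2-en-1-one | C[Si](C)(C)C#C[C@H]1CC=CC(=O)C1 | intermediate
8 | (5S)-5-ethynylcyclohex-2-en-1-one | C#C[C@H]1CC=CC(=O)C1 | intermediate
9 | (S)-2-methylglycidol, (S)-(2-methyloxiran-2-yl)methanol | C[C@]1(CO)CO1 | starting material
10 | vinylmagnesium bromide | C=C[Mg]Br | starting material
11 | (R)-2-methylpent-4-ene-1,2-diol | C=CC[C@@](C)(O)CO | intermediate
12 | (5S)-5-[(4E,6R)-6,7-dihydroxy-6-methylhepta-1,4-dien-2-yl]cyclohex-2-en-1-one | C=C(C/C=C/[C@@](C)(O)CO)[C@H]1CC=CC(=O)C1 | intermediate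
13 | formaldehyde | C=O | starting material
14 | (5S)-5-[(4E,6R)-6,7-dihydroxy-6-methylhepta-1,4-dien-2-yl]-2-(hydroxymethyl)cyclohex-2-en-1-one | C=C(C/C=C/[C@@](C)(O)CO)[C@H]1CC=C(CO)C(=O)C1 | intermediate
15 | 2-methylpropanoyl chloride | CC(C)C(Cl)=O | starting material
16 | (2R,3E)-2-hydroxy-2-methyl-6-[(1S)-4-{[(2-methylpropanoyl)oxy]methyl}-5-oxocyclohex-3-en-1-yl]hepta-3,6-dien-1-yl 2-methylpropanoate | C=C(C/C=C/[C@@](C)(O)COC(=O)C(C)C)[C@H]1CC=C(COC(=O)C(C)C)C(=O)C1 | intermediate
17 | (2R,3E)-2-hydroxy-6-[(1S,5S)-5-hydroxy-4-{[(2-methylpropanoyl)oxy]methyl}cyclohex-3-en-1-yl]-2-methylhepta-3,6-dien-1-yl 2-methylpropanoate | C=C(C/C=C/[C@@](C)(O)COC(=O)C(C)C)[C@H]1CC=C(COC(=O)C(C)C)[C@@H](O)C1 | target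

Total step count: 8. Longest linear sequence: 7 steps (steps 1, 2, 3, 5, 6, 7, 8); step 4 makes the side-chain fragment.

**Steps most likely to fail**

Step 2. The risk is insufficient facial discrimination in the Michael addition, or stalling of the acid-mediated aldol condensation and decarboxylation. The fallback sets out from 3 and comes back at 7, and closes the C4=C3 bond by a Wittig reaction instead of an aldol condensation. Enal 3 and ethyl 3-oxo-4-(triphenylphosphoranylidene)butanoate would be combined under the same (R)-diarylprolinol silyl ether with LiClO4 and 1,4-diazabicyclo[2.2.2]octane in CHCl3. The keto ester carbon should add to the iminium ion and the ylide carbon should then close the ring on the aldehyde, giving ethyl (1R,6S)-2-oxo-6-[(trimethylsilyl)ethynyl]cyclohex-3-ene-1-carboxylate F1. Krapcho dealkoxycarbonylation (LiCl, wet DMSO, 130 °C) should then give 7.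

Step 5. The risk is C–C bond formation at the terminal alkyne carbon, which gives the linear diene, or arrest of the catalyst by the enone or the diol. The fallback sets out from 8 and comes back at 12, by cross-coupling and cross-metathesis. Markovnikov hydroiodination of 8 (NaI, Me3SiCl, H2O, MeCN, 0 °C, then Et3N to revert any β-iodo ketone) should give (5S)-5-(1-iodoethenyl)cyclohex-2-en-1-one F2. Stille coupling with allyltributylstannane (Pd(PPh3)4, CuI, DMF) should give (5S)-5-(penta-1,4-dien-2-yl)cyclohex-2-en-1-one F3. The partner (R)-2-methylbut-3-ene-1,2-diol F4 would be made from racemic 2-methyl-2-vinyloxirane by palladium-catalysed dynamic kinetic asymmetric hydrolysis (Pd2(dba)3, the enantiomer of the DACH-phenyl bis(2-diphenylphosphinobenzamide) ligand that leads to the R diol, NaHCO3, Et3B, CH2Cl2/H2O). Cross-metathesis of F3 with excess F4 (second-generation Hoveyda–Grubbs catalyst RuCl2(H2IMes)(=CH-C6H4-2-OiPr), CH2Cl2, 40 °C) should give 12 with the (E)-alkene.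

Step 8. The risk is hydride delivery in the conjugate or SN2′ sense with loss of the allylic ester, or ester migration to the new alkoxide. The fallback sets out from 14 and comes back at 17, by inverting the order of reduction and acylation. Luche reduction of 14 (NaBH4, CeCl3·7H2O, MeOH, −78 °C) should give (1S,5S)-5-[(4E,6R)-6,7-dihydroxy-6-methylhepta-1,4-dien-2-yl]-2-(hydroxymethyl)cyclohex-2-en-1-ol F5. Chemoselective acylation of its two primary hydroxyls (2-methylpropanoyl chloride, 2,4,6-collidine, CH2Cl2, −78 °C) should then give 17.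

**Further compounds**
F1 | step 2 | ethyl (1R,6S)-2-oxo-6-[(trimethylsilyl)ethynyl]cyclohex-3-ene-1-carboxylate | C[Si](C)(C)C#C[C@H]1CC=CC(=O)[C@@H]1C(=O)OCC
F2 | step 5 | (5S)-5-(1-iodoethenyl)cyclohex-2-en-1-one | C=C(I)[C@H]1CC=CC(=O)C1
F3 | step 5 | (5S)-5-(penta-1,4-dien-2-yl)cyclohex-2-en-1-one | C=CCC(=C)[C@H]1CC=CC(=O)C1
F4 | step 5 | (R)-2-methylbut-3-ene-1,2-diol | C=C[C@@](C)(O)CO
F5 | step 8 | (1S,5S)-5-[(4E,6R)-6,7-dihydroxy-6-methylhepta-1,4-dien-2-yl]-2-(hydroxymethyl)cyclohex-2-en-1-ol | C=C(C/C=C/[C@@](C)(O)CO)[C@H]1CC=C(CO)[C@@H](O)C1
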